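The readings stem from a simulated flask with constants of no real substance.

How far does the starting complex get in the flask by 3.0 h, and what stops it there?

| flask | starting complex | incoming ligand | leaving ligand | protic impurity | remark | time |
|---|---|---|---|---|---|---|
| blue | 0.025 M | 0.055 M | 0.025 M | 0.025 M | run made earlier |  |
| teal | 0.038 M | 0.055 M | 0.025 M | 0.025 M | run made earlier |  |
| ochre | 0.050 M | 0.083 M | 0.025 M | 0.025 M | run made earlier |  |
| flask | 0.050 M | 0.0550 M | 0.0250 M | 0.0250 M |  | 3.0 h |

| run | time / min | starting complex / % | complex with one exchanged / % | complex with three exchanged / % |
|---|---|---|---|---|
| blue | 8.00 | 41.5 | 45.4 | 0.2 |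
| blue | 20.0 | 41.4 | 46.6 | 0.5 |
| blue | 50.0 | 41.3 | 46.6 | 0 |
| blue | 120 | 41.6 | 46.6 | 0.2 |
| teal | 25.0 | 51.9 | 40.6 | 0 |
| teal | 50.0 | 52.7 | 40.2 | 0 |
| teal | 80.0 | 52.4 | 40.5 | 0 |
| teal | 120 | 52.4 | 40.4 | 0.5 |
| ochre | 25.0 | 38.2 | 47.7 | 0.3 |
| ochre | 50.0 | 38.8 | 47.6 | 0.4 |
| ochre | 80.0 | 38.5 | 47.1 | 0.2 |
| ochre | 120 | 38.4 | 47.9 | 0.7 |

(readings scatter by 0.3 percentage points)

1. why nothing more happens at 3.0 h, or that something still does (all of the starting complex has reacted / forward and back rates have come level / the incoming ligand has run out first / it is still moving)
2. conversion of starting complex at 3.0 h
3. amount of complex with one exchanged at 3.0 h, in percent of the starting complex charged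

- what is said of complex with three exchanged includes crystals
- crystals is a solid; its amount is given per volume of the solution
- what was read earlier has a scatter of 0.3 percentage points, one standard deviation
- on the list of suspects stand: protic impurity + incoming ligand -> quenched reagent; crystals <-> complex with three exchanged; complex with two exchanged + incoming ligand <-> leaving ligand + complex with three exchanged; starting complex + incoming ligand <-> leaving ligand + complex with one exchanged; complex with one exchanged + incoming ligand <-> leaving ligand + complex with two exchanged
- the reaction counts as stopped when no species that holds the starting complex changes by six tenths of a point or more over the second half of the time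

We reckon with the usable ligand, the incoming ligand charged minus the protic impurity, taking one ligand per impurity: 0.0300 M in the flask. That is less than the 0.050 M of starting complex, so usable ligand is the limiting reagent of the first exchange. We test it on the last readings, taking two exchanged as the remainder. Counting the exchanged ligand and subtracting it from the usable ligand, the first exchange constant reads 3.85 in blue and 3.93 in ochre, though the two runs differ in starting complex and in incoming ligand.

The blue run had lost 58.5% of its starting complex by its first reading at 8.00 min, a mean slope of 0.0731 min⁻¹, and its starting complex stayed flat within the scatter afterwards. We therefore draw the flask's curve as a steep fall, a knee within minutes and a flat line up to 3.0 h. For the flask's level, our own reckoning ignores the second exchange and solves the first equilibrium against the balance of usable ligand. That gives a conversion of 42.4%. Complex with one exchanged in the flask should then level below starting complex without crossing it. A second exchange spends further ligand, so we expect a somewhat lower conversion in the flask.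

The forecast, noting that “The plateaus are flat in all three runs”, says forward and back rates have come level, with conversion 40.4% and one exchanged 35.5%. Its conversion lies below our first-exchange figure.

The flask gives forward and back rates have come level, with conversion 40.4% and one exchanged 35.5%.

    protic impurity + incoming ligand → quenched reagent (k = 4.80 L mol⁻¹ s⁻¹)
    crystals ⇌ complex with three exchanged, rate k2*(cs2 - [complex with three exchanged]) while solid is left; crystals form when [complex with three exchanged] > cs2 (solubility = 21.0 mM, k = 0.810 s⁻¹)
    complex with two exchanged + incoming ligand ⇌ leaving ligand + complex with three exchanged (K = 0.0720, k = 0.270 L mol⁻¹ s⁻¹)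
    starting complex + incoming ligand ⇌ leaving ligand + complex with one exchanged (K = 3.90, k = 0.270 L mol⁻¹ s⁻¹)
    complex with one exchanged + incoming ligand ⇌ leaving ligand + complex with two exchanged (K = 0.900, k = 0.450 L mol⁻¹ s⁻¹)

The flask's conversion stays low mainly through the depletion of incoming ligand: with that ligand held at its charge, the conversion reaches 81.0%. The forecast's one-exchanged figure would be 5 points off at 0.0487 M of ligand or 0.0313 M of impurity, and both leave the same usable ligand, 0.0237 M and 0.0237 M. In the neighbour with 0.093 M of incoming ligand, usable ligand is 0.0680 M, now above the starting complex. That flask gives conversion 66.8%, and complex with one exchanged, at 49.4%, holds most.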